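**Retrosynthetic overview**
1. The chlorine is put on last: the target comes from C-5 chlorination of the des-chloro triol.
2. The des-chloro bicycle comes from an acyclic keto-ynone in one flask: a 6-exo-dig Michael ring closure forms the cyclohexenone, then acid-driven vinylogous esterification forms the pyran.
3. The keto-ynone comes from a terminal alkyne/methyl ketone, CO and an (E)-vinyl iodide by carbonylative Sonogashira coupling.
4. The alkyne fragment comes from a temporary δ-lactone template ((S)-2-vinyloxirane, silylacetylene, methacrylate, ring-closing metathesis); OsO4 anti to the alkyne sets C-7/C-8 from C-8a, and MeLi opens the template.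
5. The vinyl iodide comes from (S)-α-methyl-γ-butyrolactone by Wittig, Takai and Shi epoxidation/5-exo cyclisation. Ring order: oxolane, temporary lactone, then cyclohexenone and pyran together.

Assumption: (S)-2-vinyloxirane and (S)-α-methyl-γ-butyrolactone are bought enantiopure (each is one catalytic step from a bulk racemate or achiral precursor).

Atom labels C-1 to C-8a are the isochromene positions of the target; primed labels are side-chain positions.

**Step 1**
Reactants: 1 (S)-2-vinyloxirane; 2 ethynyl(trimethyl)silane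
Product: 3 (2S)-2-[(trimethylsilyl)ethynyl]but-3-en-1-ol
Conditions: 2, n-BuLi, THF, −78 °C; BF3·OEt2; then 1, −78 °C; H2O
Reagents that add atoms: none
Why: Yamaguchi–Hirao alkynylation, in which the BF3-activated vinyl epoxide is opened by the lithium acetylide in an SN2 reaction at the allylic carbon, so C-8a is set with inversion of the epoxide stereocentre.

**Step 2**
Reactants: 3 (2S)-2-[(trimethylsilyl)ethynyl]but-3-en-1-ol; 4 methacryloyl chloride
Product: 5 (2S)-2-[(trimethylsilyl)ethynyl]but-3-en-1-yl methacrylate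
Conditions: Et3N, DMAP (cat.), CH2Cl2, 0 °C
Reagents that add atoms: none
Why: DMAP-catalysed acylation of the primary alcohol installs the methacrylate for ring closure without touching the stereocentre.

**Step 3**
Reactants: 5 (2S)-2-[(trimethylsilyl)ethynyl]but-3-en-1-yl methacrylate
Product: 6 (5S)-3-methyl-5-[(trimethylsilyl)ethynyl]-5,6-dihydro-2H-pyran-2-one
Conditions: second-generation Grubbs catalyst RuCl2(=CHPh)(PCy3)(H2IMes) (5 mol %), toluene, 80 °C
Reagents that add atoms: none
Why: Ring-closing metathesis between the vinyl group and the methacrylate gives the α-methyl unsaturated δ-lactone (the silylalkyne is too hindered and too close to the carbene for enyne metathesis), so C-8a now differentiates the two faces of the ring alkene.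

**Step 4**
Reactants: 6 (5S)-3-methyl-5-[(trimethylsilyl)ethynyl]-5,6-dihydro-2H-pyran-2-one
Product: 7 (3R,4R,5S)-3,4-dihydroxy-3-methyl-5-[(trimethylsilyl)ethynyl]oxan-2-one
Conditions: OsO4 (2 mol %), NMO, citric acid, t-BuOH/H2O, rt
Reagents that add atoms: N-methylmorpholine N-oxide, C[N+]1([O-])CCOCC1; water, O
Why: Upjohn syn-dihydroxylation occurs on the lactone face anti to the allylic alkynyl group, so C-7 and C-8 are set together as the cis-diol trans to the alkyne.

**Step 5**
Reactants: 7 (3R,4R,5S)-3,4-dihydroxy-3-methyl-5-[(trimethylsilyl)ethynyl]oxan-2-one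
Product: 8 (3aR,7S,7aR)-2,2,3a-trimethyl-7-[(trimethylsilyl)ethynyl]tetrahydro-4H-[1,3]dioxolo[4,5-c]pyran-4-one (acetonide of 7)
Conditions: Me2C(OMe)2, CSA (cat.), acetone, rt
Reagents that add atoms: 2,2-dimethoxypropane, COC(C)(C)OC
Why: Acid-catalysed transketalisation masks the cis-diol as an acetonide so that neither hydroxyl can add to the ynone later.

**Step 6**
Reactants: 8 acetonide lactone
Product: 10 1-[(4R,5R)-5-[(2S)-1-hydroxybut-3-yn-2-yl]-2,2,4-trimethyl-1,3-dioxolan-4-yl]ethan-1-one (in equilibrium with its six-membered hemiketal), via silylalkyne ketone 9 (not isolated)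
Conditions: MeLi (1.1 equiv), THF, −78 °C; then MeOH, K2CO3 (0.2 equiv), −78 °C → rt
Reagents that add atoms: methyllithium, [Li]C
Why: Mono-addition of MeLi to the δ-lactone stops at the stable lithium lactolate, giving the methyl ketone (C-5/C-6) and freeing the C-1 hydroxyl, and K2CO3/MeOH then protodesilylates the alkyne; no stereocentre is affected.

**Step 7**
Reactants: 11 (3S)-3-methyloxolan-2-one; 12 2-(triphenyl-λ5-phosphanylidene)propanal
Product: 14 (2E,4S)-6-hydroxy-2,4-dimethylhex-2-enal, via lactol 13 (not isolated)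
Conditions: i-Bu2AlH (1.05 equiv), toluene, −78 °C; then 12, −78 → 80 °C
Reagents that add atoms: none
Why: Partial reduction to the lactol and Wittig olefination of its open hydroxy-aldehyde form with the stabilised ylide gives the (E)-trisubstituted enal with the α-methyl stereocentre carried through.

**Step 8**
Reactants: 14 (2E,4S)-6-hydroxy-2,4-dimethylhex-2-enal
Product: 15 (3S,4E,6E)-7-iodo-3,5-dimethylhepta-4,6-dien-1-ol
Conditions: CrCl2 (6 equiv), CHI3 (2 equiv), THF/1,4-dioxane, 0 °C → rt
Reagents that add atoms: iodoform, IC(I)I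
Why: Takai iodo-olefination converts the aldehyde into the (E)-vinyl iodide through the geminal dichromium reagent and tolerates the free alcohol.

**Step 9**
Reactants: 15 (3S,4E,6E)-7-iodo-3,5-dimethylhepta-4,6-dien-1-ol
Product: 17 (2R,3E)-4-iodo-2-[(2S,3S)-3-methyloxolan-2-yl]but-3-en-2-ol, via epoxide 16 (not isolated)
Conditions: D-fructose-derived Shi ketone (0.3 equiv), KHSO5 (Oxone), K2CO3, Bu4NHSO4, MeCN/CH2(OMe)2/aq. Na2B4O7 buffer, 0 °C; then K2CO3 (0.3 equiv), MeOH, rt
Reagents that add atoms: potassium peroxymonosulfate, [K+].[O-]S(=O)(=O)OO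
Why: Shi asymmetric epoxidation attacks the electron-richer trisubstituted alkene under reagent control to give the (2R,3R)-epoxide, and base-mediated 5-exo-tet opening by the primary alcohol at the non-allylic epoxide carbon (inversion) closes the 2,3-trans-oxolane and leaves the (R)-tertiary carbinol.

**Step 10**
Reactants: 10 alkynyl hydroxy ketone; 17 (2R,3E)-4-iodo-2-[(2S,3S)-3-methyloxolan-2-yl]but-3-en-2-ol
Product: 18 (2S,6E,8R)-2-[(4R,5R)-5-acetyl-2,2,5-trimethyl-1,3-dioxolan-4-yl]-1,8-dihydroxy-8-[(2S,3S)-3-methyloxolan-2-yl]non-6-en-3-yn-5-one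
Conditions: PdCl2(PPh3)2 (5 mol %), CO (1 atm), Et3N (3 equiv), THF, rt
Reagents that add atoms: carbon monoxide, [C-]#[O+]
Why: Carbonylative Sonogashira coupling (oxidative addition of the vinyl iodide, CO insertion, alkynyl transfer) joins the fragments through the new C-3 carbonyl with retention of the (E)-alkene and without strong base.

**Step 11**
Reactants: 18 keto-ynone
Product: 21 (7R,8R,8aS)-7,8-dihydroxy-3-{(1E,3R)-3-hydroxy-3-[(2S,3S)-3-methyloxolan-2-yl]but-1-en-1-yl}-7-methyl-1,7,8,8a-tetrahydro-6H-isochromen-6-one, via enedione 19 (not isolated), via acetonide 20 (not isolated)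
Conditions: KN(SiMe3)2 (3.3 equiv), THF, −78 → 0 °C; then 2 M aq. HCl, THF, rt → 40 °C
Reagents that add atoms: none
Why: Proposed new method: the kinetic potassium enolate of the methyl ketone (the only readily enolisable site, since C-7 is quaternary) adds 6-exo-dig to the β-carbon C-4a of the tethered ynone (closest known type: intramolecular Michael/Conia-ene-type carbocyclisation of ketone enolates onto activated alkynes) to give a vinylogous 1,3-diketone, whose C-3 carbonyl is then captured by the C-1 hydroxyl under acid (vinylogous esterification, as for 1,3-diketone plus alcohol giving a β-alkoxy enone), so the carbocycle and the pyran close in one flask while the aqueous acid also removes the acetonide; no stereocentre is formed or touched.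

**Step 12**
Reactants: 21 des-chloro triol
Product: 22 (7R,8R,8aS)-5-chloro-7,8-dihydroxy-3-{(1E,3R)-3-hydroxy-3-[(2S,3S)-3-methyloxolan-2-yl]but-1-en-1-yl}-7-methyl-1,7,8,8a-tetrahydro-6H-isochromen-6-one (target)
Conditions: N-chlorosuccinimide (1.05 equiv), MeCN, 0 °C
Reagents that add atoms: N-chlorosuccinimide, O=C1CCC(=O)N1Cl
Why: Electrophilic chlorination of the doubly vinylogous ester takes place at C-5, the nucleophilic α-carbon of the push–pull dienone (the site halogenated in azaphilones), and loss of the C-5 proton restores the chromophore without touching a stereocentre.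

**Compound list**
1 | (S)-2-vinyloxirane | C=C[C@H]1CO1 | starting material
2 | ethynyl(trimethyl)silane | C#C[Si](C)(C)C | starting material
3 | (2S)-2-[(trimethylsilyl)ethynyl]but-3-en-1-ol | C=C[C@@H](C#C[Si](C)(C)C)CO | intermediate
4 | methacryloyl chloride | C=C(C)C(Cl)=O | starting material
5 | (2S)-2-[(trimethylsilyl)ethynyl]but-3-en-1-yl methacrylate | C=C[C@@H](C#C[Si](C)(C)C)COC(=O)C(C)=C | intermediate
6 | (5S)-3-methyl-5-[(trimethylsilyl)ethynyl]-5,6-dihydro-2H-pyran-2-one | CC1=C[C@@H](C#C[Si](C)(C)C)COC1=O | intermediate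
7 | (3R,4R,5S)-3,4-dihydroxy-3-methyl-5-[(trimethylsilyl)ethynyl]oxan-2-one | O=C1[C@](C)(O)[C@H](O)[C@@H](C#C[Si](C)(C)C)CO1 | intermediate
8 | (3aR,7S,7aR)-2,2,3a-trimethyl-7-[(trimethylsilyl)ethynyl]tetrahydro-4H-[1,3]dioxolo[4,5-c]pyran-4-one (acetonide of 7) | O=C1[C@]2(C)OC(C)(C)O[C@@H]2[C@@H](C#C[Si](C)(C)C)CO1 | intermediate
9 | 1-[(4R,5R)-5-[(2S)-1-hydroxy-4-(trimethylsilyl)but-3-yn-2-yl]-2,2,4-trimethyl-1,3-dioxolan-4-yl]ethan-1-one | CC(=O)[C@]1(C)OC(C)(C)O[C@@H]1[C@@H](C#C[Si](C)(C)C)CO | intermediate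
10 | 1-[(4R,5R)-5-[(2S)-1-hydroxybut-3-yn-2-yl]-2,2,4-trimethyl-1,3-dioxolan-4-yl]ethan-1-one | CC(=O)[C@]1(C)OC(C)(C)O[C@@H]1[C@@H](C#C)CO | intermediate
11 | (3S)-3-methyloxolan-2-one [(S)-α-methyl-γ-butyrolactone] | C[C@H]1CCOC1=O | starting material
12 | 2-(triphenyl-λ5-phosphanylidene)propanal | CC(C=O)=P(c1ccccc1)(c1ccccc1)c1ccccc1 | starting material
13 | (3S)-3-methyloxolan-2-ol (lactol, anomer mixture) | C[C@H]1CCOC1O | intermediate
14 | (2E,4S)-6-hydroxy-2,4-dimethylhex-2-enal | OCC[C@H](C)/C=C(\C)C=O | intermediate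
15 | (3S,4E,6E)-7-iodo-3,5-dimethylhepta-4,6-dien-1-ol | OCC[C@H](C)/C=C(\C)/C=C/I | intermediate
16 | (3S)-3-[(2R,3R)-3-[(E)-2-iodoethenyl]-3-methyloxiran-2-yl]butan-1-ol | OCC[C@H](C)[C@H]1O[C@]1(C)/C=C/I | intermediate
17 | (2R,3E)-4-iodo-2-[(2S,3S)-3-methyloxolan-2-yl]but-3-en-2-ol | C[C@H]1CCO[C@@H]1[C@](C)(O)/C=C/I | intermediate
18 | (2S,6E,8R)-2-[(4R,5R)-5-acetyl-2,2,5-trimethyl-1,3-dioxolan-4-yl]-1,8-dihydroxy-8-[(2S,3S)-3-methyloxolan-2-yl]non-6-en-3-yn-5-one | C[C@H]1CCO[C@@H]1[C@](C)(O)/C=C/C(=O)C#C[C@@H](CO)[C@H]1OC(C)(C)O[C@@]1(C)C(C)=O | intermediate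
19 | Michael adduct: acetonide-protected cyclohexanone carrying the exocyclic (Z)-acylmethylene at C-4a (vinylogous 1,3-diketone) and the free CH2OH at C-8a | C[C@H]1CCO[C@@H]1[C@](C)(O)/C=C/C(=O)/C=C1/CC(=O)[C@]2(C)OC(C)(C)O[C@@H]2[C@@H]1CO | intermediate
20 | 7,8-O-isopropylidene derivative of 21 | C[C@H]1CCO[C@@H]1[C@](C)(O)/C=C/C1=CC2=CC(=O)[C@]3(C)OC(C)(C)O[C@@H]3[C@@H]2CO1 | intermediate
21 | (7R,8R,8aS)-7,8-dihydroxy-3-{(1E,3R)-3-hydroxy-3-[(2S,3S)-3-methyloxolan-2-yl]but-1-en-1-yl}-7-methyl-1,7,8,8a-tetrahydro-6H-isochromen-6-one | C[C@H]1CCO[C@@H]1[C@](C)(O)/C=C/C1=CC2=CC(=O)[C@](C)(O)[C@H](O)[C@@H]2CO1 | intermediate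
22 | (7R,8R,8aS)-5-chloro-7,8-dihydroxy-3-{(1E,3R)-3-hydroxy-3-[(2S,3S)-3-methyloxolan-2-yl]but-1-en-1-yl}-7-methyl-1,7,8,8a-tetrahydro-6H-isochromen-6-one | C[C@H]1CCO[C@@H]1[C@](C)(O)/C=C/C1=CC2=C(Cl)C(=O)[C@](C)(O)[C@H](O)[C@@H]2CO1 | target

**Totals**
Total step count: 12. Longest linear sequence: 9 (steps 1–6, 10, 11, 12); the vinyl iodide branch is 3 steps (7–9).

**Three steps most likely to fail**

Step 11 (double annulation). The risk is that base removes the propargylic C-8a hydrogen of the ynone (allenone formation, epimerisation or β-alkoxide loss) faster than the methyl-ketone enolate cyclises. The fallback sets out from 18 and returns at 21 with a neutral carbon nucleophile. TMSOTf/Et3N converts 18 into the tris(trimethylsilyl) derivative F1 (trimethylsilyl enol ether of the methyl ketone, both hydroxyls silylated). TiCl4 in CH2Cl2 at −78 °C then effects an intramolecular Mukaiyama–Michael addition onto the ynone to give the bis(trimethylsilyl) ether of the enedione F2. Aqueous HCl desilylates, closes the pyran and removes the acetonide to give 21.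

Step 10 (carbonylative coupling). The risk is direct, CO-free enyne coupling or alkoxycarbonylation by the free primary alcohol. The fallback sets out from 17 (with 10) and returns at 18 by nucleophilic alkynylation and oxidation. 17 is treated with MeLi then t-BuLi at −78 °C and quenched with DMF to give (2E,4R)-4-hydroxy-4-[(2S,3S)-3-methyloxolan-2-yl]pent-2-enal F3. Zn(OTf)2/Et3N-mediated addition of alkyne 10 to F3 gives the C-5 carbinol of 18 F4 as an inconsequential epimer mixture. MnO2 oxidises only this allylic/propargylic alcohol to give 18.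

Step 9 (Shi epoxidation/cyclisation). The risks are 6-endo opening at the allylic epoxide carbon and imperfect site selectivity on the iodo-diene. The fallback sets out from 14 and returns at 17, moving the epoxidation to an allylic alcohol. NaBH4/CeCl3 reduces 14 to (2E,4S)-2,4-dimethylhex-2-ene-1,6-diol F5. Sharpless asymmetric epoxidation (Ti(OiPr)4, D-(−)-diethyl tartrate, t-BuOOH) gives (3S)-3-[(2R,3R)-3-(hydroxymethyl)-3-methyloxiran-2-yl]butan-1-ol F6. With no vinyl group on the epoxide, CSA-promoted 5-exo opening with inversion gives (2R)-2-[(2S,3S)-3-methyloxolan-2-yl]propane-1,2-diol F7. TEMPO/PhI(OAc)2 oxidises the primary alcohol to (2S)-2-hydroxy-2-[(2S,3S)-3-methyloxolan-2-yl]propanal F8, and Takai iodo-olefination (CHI3, CrCl2) returns 17.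

**Further compounds**
F1 | step 11 | tris(trimethylsilyl) derivative of 18 (silyl enol ether of the methyl ketone, both hydroxyls as trimethylsilyl ethers) | C[C@H]1CCO[C@@H]1[C@](C)(O[Si](C)(C)C)/C=C/C(=O)C#C[C@@H](CO[Si](C)(C)C)[C@H]1OC(C)(C)O[C@@]1(C)C(=C)O[Si](C)(C)C
F2 | step 11 | bis(trimethylsilyl) ether of enedione 19 | C[C@H]1CCO[C@@H]1[C@](C)(O[Si](C)(C)C)/C=C/C(=O)/C=C1/CC(=O)[C@]2(C)OC(C)(C)O[C@@H]2[C@@H]1CO[Si](C)(C)C
F3 | step 10 | (2E,4R)-4-hydroxy-4-[(2S,3S)-3-methyloxolan-2-yl]pent-2-enal | C[C@H]1CCO[C@@H]1[C@](C)(O)/C=C/C=O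
F4 | step 10 | C-5 carbinol of 18 (epimer mixture at the new carbinol) | C[C@H]1CCO[C@@H]1[C@](C)(O)/C=C/C(O)C#C[C@@H](CO)[C@H]1OC(C)(C)O[C@@]1(C)C(C)=O
F5 | step 9 | (2E,4S)-2,4-dimethylhex-2-ene-1,6-diol | OCC[C@H](C)/C=C(\C)CO
F6 | step 9 | (3S)-3-[(2R,3R)-3-(hydroxymethyl)-3-methyloxiran-2-yl]butan-1-ol | OCC[C@H](C)[C@H]1O[C@]1(C)CO
F7 | step 9 | (2R)-2-[(2S,3S)-3-methyloxolan-2-yl]propane-1,2-diol | C[C@H]1CCO[C@@H]1[C@](C)(O)CO
F8 | step 9 | (2S)-2-hydroxy-2-[(2S,3S)-3-methyloxolan-2-yl]propanal | C[C@H]1CCO[C@@H]1[C@](C)(O)C=O
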